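**Plan**

1. Atom labels: ring C1' carries the side chain, C3' the methoxy group, C5' the hydroxyl, and C6' is the CH between C1' and C5'; chain C1 is benzylic, C2 bears the acetate, C13 the primary hydroxyl.
2. Enabling feature: the benzene ring is oxygenated on alternate carbons (C3', C5') and the chain carries oxygen at C2, β to the ring. This is the 1,3-oxygen pattern of a folded poly-β-carbonyl chain, so the arene can be unravelled into a masked 3,5-diketo acid and closed again by an aldol.
3. Cuts, in retrosynthetic order: the acetate C–O bond and two benzyl-type O-protections; a carboxyl carbon is put back on C6' and tied to O5' as an acetonide; the ring is opened at C1'–C6' (aldol); then C1'–C2' (Claisen acylation), C3'–C4' (acetylation of the dioxinone methyl) and side-chain C1–C2 (malonate homologation).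
4. Forward: the C12 hydroxy acid is extended to a C14 β-keto ester, reduced, silylated and converted to a Weinreb amide; this acylates the dianion of the acetonyl-dioxinone; the benzene ring, the only ring of the target, then closes in one step from the open diketo-dioxinone.
5. After ring formation the single free phenol is methylated, the auxiliary carboxyl is removed, and a benzyl/silyl/acetyl exchange delivers the mono-acetate.
6. Stereochemistry: the only stereocentre (C2, R) is set by RuCl2[(R)-BINAP] hydrogenation of the β-keto ester and carried unchanged; it is never α to a carbonyl and no later step breaks its C–O bond.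

Key step: step 8

**Route**

Step 1
Reactants: 1 12-hydroxydodecanoic acid
Product: 3 12-(benzyloxy)dodecanoic acid, via benzyl 12-(benzyloxy)dodecanoate 2 (not isolated)
Conditions: NaH (3 equiv), BnBr (2.4 equiv), Bu4NI (cat.), THF–DMF, 0 °C → rt; then NaOH, MeOH–H2O, 60 °C; HCl to pH 2
Reagents that add atoms: benzyl bromide, BrCc1ccccc1; sodium hydroxide, [Na+].[OH-] (supplies the carboxyl oxygen on saponification)
Why: Williamson alkylation of the alkoxide and the carboxylate with excess benzyl bromide, followed by saponification of the benzyl ester in the same flask, should leave only the base-stable benzyl ether on the primary alcohol.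

Step 2
Reactants: 3 12-(benzyloxy)dodecanoic acid; 4 potassium methyl malonate
Product: 6 methyl 14-(benzyloxy)-3-oxotetradecanoate, via acyl imidazole 5 (not isolated)
Conditions: 1,1'-carbonyldiimidazole (CDI), THF, rt; then 4, MgCl2, THF, rt → 50 °C; 1 M HCl work-up
Reagents that add atoms: 1,1'-carbonyldiimidazole, O=C(n1ccnc1)n1ccnc1 (its imidazolyl group stays only in 5)
Why: Masamune homologation, in which the acyl imidazole C-acylates the magnesium enolate of the malonate half ester and loss of CO2 from the acylmalonate gives the β-keto ester under nearly neutral conditions.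

Step 3
Reactants: 6 methyl 14-(benzyloxy)-3-oxotetradecanoate
Product: 7 methyl (R)-14-(benzyloxy)-3-hydroxytetradecanoate
Conditions: H2 (10 bar), RuCl2[(R)-BINAP] (0.5 mol %), MeOH, 50 °C
Reagents that add atoms: none
Why: Noyori asymmetric hydrogenation, in which the β-keto ester chelates divalent ruthenium through both carbonyls and the (R)-BINAP ligand directs hydride to the face that gives the (R)-carbinol, as for simple 3-oxoalkanoates, while the benzyl ether is inert to this homogeneous catalyst.

Step 4
Reactants: 7 methyl (R)-14-(benzyloxy)-3-hydroxytetradecanoate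
Product: 8 methyl (R)-14-(benzyloxy)-3-(tert-butyldimethylsilyloxy)tetradecanoate
Conditions: TBSCl, imidazole, DMF, rt
Reagents that add atoms: tert-butyldimethylsilyl chloride, CC(C)(C)[Si](C)(C)Cl
Why: Imidazole-promoted silylation of a secondary alcohol is routine, and the silyl ether keeps this oxygen from adding to the ketones, the dioxinone carbonyl or the ring carboxyl in later steps.

Step 5
Reactants: 8 methyl (R)-14-(benzyloxy)-3-(tert-butyldimethylsilyloxy)tetradecanoate
Product: 9 (R)-14-(benzyloxy)-3-(tert-butyldimethylsilyloxy)-N-methoxy-N-methyltetradecanamide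
Conditions: MeNH(OMe)·HCl, iPrMgCl, THF, −20 → 0 °C; aq. NH4Cl
Reagents that add atoms: N,O-dimethylhydroxylamine hydrochloride, CNOC.Cl
Why: Weinreb amide formation by direct aminolysis of the methyl ester with the chloromagnesium amide is fast at low temperature and should leave the β-silyloxy group in place.

Step 6
Reactants: 10 2,2,6-trimethyl-4H-1,3-dioxin-4-one
Product: 11 2,2-dimethyl-6-(2-oxopropyl)-4H-1,3-dioxin-4-one
Conditions: LiN(SiMe3)2, THF, −78 °C; then AcCl, −78 → −20 °C
Reagents that add atoms: acetyl chloride, CC(=O)Cl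
Why: Deprotonation of the 6-methyl group gives the lithium dienolate, which is C-acylated at its terminal carbon by acetyl chloride (vinylogous Claisen-type acylation).

Step 7
Reactants: 11 2,2-dimethyl-6-(2-oxopropyl)-4H-1,3-dioxin-4-one; 9 (R)-14-(benzyloxy)-3-(tert-butyldimethylsilyloxy)-N-methoxy-N-methyltetradecanamide
Product: 12 6-[(R)-17-(benzyloxy)-6-(tert-butyldimethylsilyloxy)-2,4-dioxoheptadecyl]-2,2-dimethyl-4H-1,3-dioxin-4-one
Conditions: 11, LiN(iPr)2 (2.1 equiv per 11), THF, −78 °C; Et2Zn; then 9, −78 → −20 °C; aq. NH4Cl; crude 12 taken on after extractive work-up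
Reagents that add atoms: none
Why: Claisen-type acylation of the β-dicarbonyl dianion at its terminal, most nucleophilic carbon, in which the Weinreb amide holds the adduct as a metal chelate until the quench and Et2Zn tempers the basicity that could otherwise enolise the amide and expel the β-silyloxy group.

Step 8
Reactants: 12 6-[(R)-17-(benzyloxy)-6-(tert-butyldimethylsilyloxy)-2,4-dioxoheptadecyl]-2,2-dimethyl-4H-1,3-dioxin-4-one
Product: 14 5-[(R)-13-(benzyloxy)-2-(tert-butyldimethylsilyloxy)tridecyl]-7-hydroxy-2,2-dimethyl-4H-benzo[d][1,3]dioxin-4-one, via cyclic aldol adduct 13 (not isolated)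
Conditions: Et3N, CH2Cl2, rt
Reagents that add atoms: none
Why: Et3N enolises the 1,3-diketone/dioxinone array, the enol(ate) conjugated through the dioxinone C5=C6 bond adds by its α-carbon (dioxinone C5, future C6') to the C4 ketone of the side chain (future C1') to give the β-hydroxy ketone 13, and loss of water followed by enolisation of the remaining ring ketone gives the phenol and the aromatic ring. The closest known reaction type is the amine-mediated aldol aromatisation of 6-(2,4-dioxoalkyl)-1,3-dioxin-4-ones to acetonide-protected resorcylates, the laboratory counterpart of the C2–C7 aldol folding of a tetraketide. The one ring formed is the benzene ring, closed in the 6-(enolendo)-exo-trig mode (the nucleophilic C5=C6 enol unit lies inside the new ring, the ketone oxygen outside). No stereocentre is created, and the existing C–OSi centre, which sits β to the reacting ketone, is not affected. The step needs C-aldol closure at the dioxinone α-carbon in preference to Claisen closure onto the carboxyl carbon, O-cyclisation to a pyranone, retro-[4+2] to an acyl ketene and β-elimination of silanolate; the dioxinone secures this by holding the carboxyl carbon as a poorly electrophilic vinylogous carbonate and placing its α-carbon six atoms from the ketone, room temperature keeps the dioxinone intact, and the silyl ether stops the C2 oxygen from adding to a ketone or to the dioxinone carbonyl. Because the acetonide ties the carboxyl to the ortho oxygen, only the hydroxyl para to the carboxyl is left free for the following methylation.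

Step 9
Reactants: 14 5-[(R)-13-(benzyloxy)-2-(tert-butyldimethylsilyloxy)tridecyl]-7-hydroxy-2,2-dimethyl-4H-benzo[d][1,3]dioxin-4-one
Product: 15 5-[(R)-13-(benzyloxy)-2-(tert-butyldimethylsilyloxy)tridecyl]-7-methoxy-2,2-dimethyl-4H-benzo[d][1,3]dioxin-4-one
Conditions: MeI, K2CO3, acetone, rt
Reagents that add atoms: iodomethane, CI
Why: Williamson methylation of the only free phenol fixes the position of the methyl ether, since the second ring oxygen is locked in the acetonide.

Step 10
Reactants: 15 5-[(R)-13-(benzyloxy)-2-(tert-butyldimethylsilyloxy)tridecyl]-7-methoxy-2,2-dimethyl-4H-benzo[d][1,3]dioxin-4-one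
Product: 17 3-[(R)-13-(benzyloxy)-2-(tert-butyldimethylsilyloxy)tridecyl]-5-methoxyphenol, via ring carboxylic acid 16 (not isolated)
Conditions: KOH, EtOH–H2O, reflux; neutral aqueous work-up
Reagents that add atoms: potassium hydroxide, [K+].[OH-] (its oxygen stays only in 16)
Why: Hydroxide opens the aryl-ester-like dioxinone with loss of acetone, and the electron-rich 2-hydroxy-4-methoxy-6-alkylbenzoate should then undergo protodecarboxylation by ipso-protonation in the hot alkaline medium, as in the hydrolysis–decarboxylation of 6-alkylresorcylates to 5-alkylresorcinols, while the base-stable silyl ether prevents lactonisation to a dihydroisocoumarin.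

Step 11
Reactants: 17 3-[(R)-13-(benzyloxy)-2-(tert-butyldimethylsilyloxy)tridecyl]-5-methoxyphenol
Product: 18 1-(benzyloxy)-3-[(R)-13-(benzyloxy)-2-(tert-butyldimethylsilyloxy)tridecyl]-5-methoxybenzene
Conditions: BnBr, K2CO3, DMF, rt
Reagents that add atoms: benzyl bromide, BrCc1ccccc1
Why: Williamson benzylation of the phenoxide masks the phenol so that only the secondary alcohol is acetylated later, and this benzyl ether can be removed together with the chain benzyl ether at the end.

Step 12
Reactants: 18 1-(benzyloxy)-3-[(R)-13-(benzyloxy)-2-(tert-butyldimethylsilyloxy)tridecyl]-5-methoxybenzene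
Product: 19 (R)-13-(benzyloxy)-1-[3-(benzyloxy)-5-methoxyphenyl]tridecan-2-ol
Conditions: Bu4NF, THF, rt
Reagents that add atoms: none
Why: Fluoride-induced cleavage of the silyl ether, driven by Si–F bond formation, frees the secondary alcohol without touching either benzyl ether or the stereocentre.

Step 13
Reactants: 19 (R)-13-(benzyloxy)-1-[3-(benzyloxy)-5-methoxyphenyl]tridecan-2-ol
Product: 20 (R)-13-(benzyloxy)-1-[3-(benzyloxy)-5-methoxyphenyl]tridecan-2-yl acetate
Conditions: Ac2O, pyridine, DMAP (cat.), CH2Cl2, rt
Reagents that add atoms: acetic anhydride, CC(=O)OC(C)=O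
Why: DMAP-catalysed acylation of the only free hydroxyl takes place at oxygen, so the C–O bond and the (R) configuration are retained.

Step 14
Reactants: 20 (R)-13-(benzyloxy)-1-[3-(benzyloxy)-5-methoxyphenyl]tridecan-2-yl acetate
Product: 21 (R)-13-hydroxy-1-(3-hydroxy-5-methoxyphenyl)tridecan-2-yl acetate
Conditions: H2 (1 atm), Pd/C, EtOAc–EtOH, rt
Reagents that add atoms: none
Why: Heterogeneous hydrogenolysis should cleave the aryl benzyl and alkyl benzyl ethers in one operation, whereas the homobenzylic acetate, which is not a benzylic C–O bond, and the aryl methyl ether remain.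

**Compound list**

1 | 12-hydroxydodecanoic acid | OCCCCCCCCCCCC(=O)O | starting material
2 | benzyl 12-(benzyloxy)dodecanoate (formed in the flask in step 1) | O=C(CCCCCCCCCCCOCc1ccccc1)OCc1ccccc1 | intermediate
3 | 12-(benzyloxy)dodecanoic acid | OC(=O)CCCCCCCCCCCOCc1ccccc1 | intermediate
4 | potassium methyl malonate | COC(=O)CC(=O)[O-].[K+] | starting material
5 | 1-[12-(benzyloxy)dodecanoyl]-1H-imidazole (formed in the flask in step 2) | O=C(CCCCCCCCCCCOCc1ccccc1)n1ccnc1 | intermediate
6 | methyl 14-(benzyloxy)-3-oxotetradecanoate | COC(=O)CC(=O)CCCCCCCCCCCOCc1ccccc1 | intermediate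
7 | methyl (R)-14-(benzyloxy)-3-hydroxytetradecanoate | COC(=O)C[C@@H](CCCCCCCCCCCOCc1ccccc1)O | intermediate
8 | methyl (R)-14-(benzyloxy)-3-(tert-butyldimethylsilyloxy)tetradecanoate | COC(=O)C[C@@H](CCCCCCCCCCCOCc1ccccc1)O[Si](C)(C)C(C)(C)C | intermediate
9 | (R)-14-(benzyloxy)-3-(tert-butyldimethylsilyloxy)-N-methoxy-N-methyltetradecanamide | CON(C)C(=O)C[C@@H](CCCCCCCCCCCOCc1ccccc1)O[Si](C)(C)C(C)(C)C | intermediate
10 | 2,2,6-trimethyl-4H-1,3-dioxin-4-one | CC1=CC(=O)OC(C)(C)O1 | starting material
11 | 2,2-dimethyl-6-(2-oxopropyl)-4H-1,3-dioxin-4-one | CC(=O)CC1=CC(=O)OC(C)(C)O1 | intermediate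
12 | 6-[(R)-17-(benzyloxy)-6-(tert-butyldimethylsilyloxy)-2,4-dioxoheptadecyl]-2,2-dimethyl-4H-1,3-dioxin-4-one | CC1(C)OC(=O)C=C(CC(=O)CC(=O)C[C@@H](CCCCCCCCCCCOCc2ccccc2)O[Si](C)(C)C(C)(C)C)O1 | intermediate
13 | 5-[(R)-13-(benzyloxy)-2-(tert-butyldimethylsilyloxy)tridecyl]-5-hydroxy-2,2-dimethyl-5,6-dihydro-4H-benzo[d][1,3]dioxine-4,7(4aH)-dione (cyclic aldol adduct, both transient ring centres unassigned, formed in the flask in step 8) | CC1(C)OC(=O)C2C(=CC(=O)CC2(O)C[C@@H](CCCCCCCCCCCOCc3ccccc3)O[Si](C)(C)C(C)(C)C)O1 | intermediate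
14 | 5-[(R)-13-(benzyloxy)-2-(tert-butyldimethylsilyloxy)tridecyl]-7-hydroxy-2,2-dimethyl-4H-benzo[d][1,3]dioxin-4-one | CC1(C)OC(=O)c2c(C[C@@H](CCCCCCCCCCCOCc3ccccc3)O[Si](C)(C)C(C)(C)C)cc(O)cc2O1 | intermediate
15 | 5-[(R)-13-(benzyloxy)-2-(tert-butyldimethylsilyloxy)tridecyl]-7-methoxy-2,2-dimethyl-4H-benzo[d][1,3]dioxin-4-one | CC1(C)OC(=O)c2c(C[C@@H](CCCCCCCCCCCOCc3ccccc3)O[Si](C)(C)C(C)(C)C)cc(OC)cc2O1 | intermediate
16 | 6-[(R)-13-(benzyloxy)-2-(tert-butyldimethylsilyloxy)tridecyl]-2-hydroxy-4-methoxybenzoic acid (formed in the flask in step 10) | OC(=O)c1c(O)cc(OC)cc1C[C@@H](CCCCCCCCCCCOCc2ccccc2)O[Si](C)(C)C(C)(C)C | intermediate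
17 | 3-[(R)-13-(benzyloxy)-2-(tert-butyldimethylsilyloxy)tridecyl]-5-methoxyphenol | COc1cc(O)cc(C[C@@H](CCCCCCCCCCCOCc2ccccc2)O[Si](C)(C)C(C)(C)C)c1 | intermediate
18 | 1-(benzyloxy)-3-[(R)-13-(benzyloxy)-2-(tert-butyldimethylsilyloxy)tridecyl]-5-methoxybenzene | COc1cc(OCc2ccccc2)cc(C[C@@H](CCCCCCCCCCCOCc3ccccc3)O[Si](C)(C)C(C)(C)C)c1 | intermediate
19 | (R)-13-(benzyloxy)-1-[3-(benzyloxy)-5-methoxyphenyl]tridecan-2-ol | COc1cc(OCc2ccccc2)cc(C[C@@H](CCCCCCCCCCCOCc3ccccc3)O)c1 | intermediate
20 | (R)-13-(benzyloxy)-1-[3-(benzyloxy)-5-methoxyphenyl]tridecan-2-yl acetate | COc1cc(OCc2ccccc2)cc(C[C@@H](CCCCCCCCCCCOCc3ccccc3)OC(C)=O)c1 | intermediate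
21 | (R)-13-hydroxy-1-(3-hydroxy-5-methoxyphenyl)tridecan-2-yl acetate | COc1cc(O)cc(C[C@@H](CCCCCCCCCCCO)OC(C)=O)c1 | target

**Step count and risks**

Total step count: 14. Longest linear sequence: 13 steps (1 to 21 through steps 1–5 and 7–14); step 6 is a one-step side branch.

Steps most likely to fail:

Step 7. The strongly basic dianion may enolise the amide, which would expel the β-silyloxy group, or proton transfer may stop the coupling at partial conversion. The fallback replaces the Claisen acylation by an aldol addition and oxidation; it sets out from 9 and comes back at 12. Reduction of 9 with iBu2AlH (THF, −78 °C) should give (R)-14-(benzyloxy)-3-(tert-butyldimethylsilyloxy)tetradecanal F1. Addition of the dilithium dianion of 11 (LiN(iPr)2, THF, −78 °C) to this aldehyde, much faster than enolisation, should give 6-[(6R)-17-(benzyloxy)-6-(tert-butyldimethylsilyloxy)-4-hydroxy-2-oxoheptadecyl]-2,2-dimethyl-4H-1,3-dioxin-4-one F2 as both C4 epimers. Oxidation of the new carbinol with Dess–Martin periodinane (CH2Cl2, NaHCO3, rt) then returns 12.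

Step 8. Under amine base the ring closure may be outrun by elimination of silanolate from the β-silyloxy ketone or by O-cyclisation, or dehydration of the aldol adduct may stall. The fallback makes the same C1'–C6' bond and the same ring on an open-chain ester instead of the dioxinone; it sets out from 12 and comes back at 17. Heating 12 in toluene with methanol (110 °C) should release acetone by retro-[4+2] and trap the acyl ketene as methyl (R)-20-(benzyloxy)-9-(tert-butyldimethylsilyloxy)-3,5,7-trioxoicosanoate F3. Cs2CO3 in methanol followed by acetic acid should effect the aldol aromatisation to methyl 6-[(R)-13-(benzyloxy)-2-(tert-butyldimethylsilyloxy)tridecyl]-2,4-dihydroxybenzoate F4. One equivalent of MeI with K2CO3 in acetone should methylate the hydroxyl para to the ester, the ortho hydroxyl being held by a hydrogen bond to the ester, giving methyl 6-[(R)-13-(benzyloxy)-2-(tert-butyldimethylsilyloxy)tridecyl]-2-hydroxy-4-methoxybenzoate F5. Hot aqueous-alcoholic KOH then saponifies and decarboxylates F5 through acid 16 to 17.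

Step 10. Decarboxylation may remain incomplete in the alkaline medium, or the silyl ether may be lost, after which the freed C2 hydroxyl can lactonise onto the ring carboxyl on neutralisation. The fallback separates ring opening, ester cleavage and decarboxylation into mild stages; it sets out from 15 and comes back at 17. Allyl alcohol with K2CO3 (THF, rt) should open the dioxinone by transesterification, with loss of acetone, to allyl 6-[(R)-13-(benzyloxy)-2-(tert-butyldimethylsilyloxy)tridecyl]-2-hydroxy-4-methoxybenzoate F6. Pd(PPh3)4 (zerovalent palladium) with morpholine in THF should remove the allyl group under neutral conditions to give acid 16, here isolated. Heating 16 in toluene at 100 °C should bring about thermal protodecarboxylation to 17.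

**Further compounds**

F1 | step 7 | (R)-14-(benzyloxy)-3-(tert-butyldimethylsilyloxy)tetradecanal | O=CC[C@@H](CCCCCCCCCCCOCc1ccccc1)O[Si](C)(C)C(C)(C)C
F2 | step 7 | 6-[(6R)-17-(benzyloxy)-6-(tert-butyldimethylsilyloxy)-4-hydroxy-2-oxoheptadecyl]-2,2-dimethyl-4H-1,3-dioxin-4-one (both C4 epimers) | CC1(C)OC(=O)C=C(CC(=O)CC(O)C[C@@H](CCCCCCCCCCCOCc2ccccc2)O[Si](C)(C)C(C)(C)C)O1
F3 | step 8 | methyl (R)-20-(benzyloxy)-9-(tert-butyldimethylsilyloxy)-3,5,7-trioxoicosanoate | COC(=O)CC(=O)CC(=O)CC(=O)C[C@@H](CCCCCCCCCCCOCc1ccccc1)O[Si](C)(C)C(C)(C)C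
F4 | step 8 | methyl 6-[(R)-13-(benzyloxy)-2-(tert-butyldimethylsilyloxy)tridecyl]-2,4-dihydroxybenzoate | COC(=O)c1c(O)cc(O)cc1C[C@@H](CCCCCCCCCCCOCc2ccccc2)O[Si](C)(C)C(C)(C)C
F5 | step 8 | methyl 6-[(R)-13-(benzyloxy)-2-(tert-butyldimethylsilyloxy)tridecyl]-2-hydroxy-4-methoxybenzoate | COC(=O)c1c(O)cc(OC)cc1C[C@@H](CCCCCCCCCCCOCc2ccccc2)O[Si](C)(C)C(C)(C)C
F6 | step 10 | allyl 6-[(R)-13-(benzyloxy)-2-(tert-butyldimethylsilyloxy)tridecyl]-2-hydroxy-4-methoxybenzoate | C=CCOC(=O)c1c(O)cc(OC)cc1C[C@@H](CCCCCCCCCCCOCc2ccccc2)O[Si](C)(C)C(C)(C)C
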